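Ring A is disconnected at two bonds, C(CH3)–C(OCH3) and C(butanoyl)–C(OH). The neighbouring ring A carbons C–butanoyl and C–OCH3, flanked by C–OH on one side and C–CH3 on the other, are supplied together by the alkyne 1-methoxyhex-1-yn-3-one. An Alder–Rickert sequence adds this ynone across a 1,3-bis(trimethylsilyloxy)cyclohexa-1,3-diene, and the bicyclo[2.2.2]octadiene expels ethene, so hexasubstituted aromatic ring A forms in one operation. The precursor is the tetrakis(trimethylsilyl) dienol ether of 2-[(ring B)methyl]-4-methylcyclohexane-1,3-dione. It is assembled from propionylfilicinic acid, a CH2 unit and 4-methylcyclohexane-1,3-dione by a directed Mannich exchange.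

Key step: step 5

Remark: 4-methylcyclohexane-1,3-dione (3) and N-methoxy-N-methylbutanamide (7) are taken as catalogue compounds; 3 is racemic, its stereocentre disappears in step 4, and the target is achiral.
Remark: of the two conjugated dienol ethers that 5 can form, only the one enolised toward the methyl-bearing C4 carries the ring A methyl into the arene (the C6 isomer would lose propene), so step 4 is run under equilibrating conditions that favour the more substituted diene.
Remark: the acidic enols of ring B are capped as trimethylsilyl ethers in the same operation, because free enol OH groups would protonate the diene; all four silyl groups leave together in step 6.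

Step 1
Reactants: 1 flopropione
Product: 2 propionylfilicinic acid
Conditions: MeI (2.2 equiv), NaOMe (3 equiv), MeOH, 0 °C → rt; aq. HCl
Reagents that add atoms: iodomethane, CI
Why: Base-mediated C-methylation of the acylphloroglucinol anion, in which the second methyl enters the ring carbon that is already methylated and so dearomatises the ring to the gem-dimethyl triketone (the standard entry to acylfilicinic acids); under- and over-methylated congeners should be removed by crystallisation.

Step 2
Reactants: 2 propionylfilicinic acid; 3 4-methylcyclohexane-1,3-dione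
Product: 5 2-[(ring B)methyl]-4-methylcyclohexane-1,3-dione, via ring B Mannich base 4 (not isolated)
Conditions: [Me2N=CH2]I (1.0 equiv), MeCN, 0 °C → rt; then 3 (2.0 equiv), NaOAc (1.5 equiv), 50 °C
Reagents that add atoms: N,N-dimethylmethyleneiminium iodide (Eschenmoser's salt), C=[N+](C)C.[I-]
Why: Mannich aminomethylation at the only free ring carbon of 2, then loss of dimethylamine to a ring B quinone methide and Michael addition of the C2 enol carbon of 3 (Mannich-base exchange), so the CH2 link is built without free formaldehyde and the homodimer of 2 cannot form, while the surplus of 3 suppresses a second alkylation at C2.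

Step 3
Reactants: 6 chloroacetaldehyde dimethyl acetal; 7 N-methoxy-N-methylbutanamide
Product: 9 1-methoxyhex-1-yn-3-one, via lithium methoxyacetylide 8 (not isolated)
Conditions: Et2NH (3.3 equiv), n-BuLi (3.1 equiv), THF, 0 °C; 6 (1.0 equiv), 0 °C; 7 (0.8 equiv), −78 → 0 °C; cold aq. NaH2PO4
Reagents that add atoms: none
Why: Two base-induced eliminations and a deprotonation convert the chloroacetal into the alkoxyacetylide, which is acylated in a Weinreb ketone synthesis whose chelated tetrahedral adduct prevents a second addition, and the buffered acidic quench protonates the amines before they can add to the ynone.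

Step 4
Reactants: 5 2-[(ring B)methyl]-4-methylcyclohexane-1,3-dione
Product: 10 tetrakis(trimethylsilyl) dienol ether of 5
Conditions: Et3N (6 equiv), then Me3SiOTf (4.4 equiv), toluene, 0 → 40 °C; upper phase decanted under argon, concentrated, used crude
Reagents that add atoms: trimethylsilyl trifluoromethanesulfonate, C[Si](C)(C)OS(=O)(=O)C(F)(F)F
Why: Soft enolisation and O-silylation in which the three enolic OH groups are capped first and the vinylogous silyl ester carbonyl of the dione ring is then O-silylated and deprotonated at an alpha carbon; because triethylammonium triflate can reprotonate the diene terminus, this last deprotonation is reversible and the more substituted C3=C4(CH3) dienol ether should predominate, and keeping the amine in excess guards against acid-induced ring closure between the two rings.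

Step 5
Reactants: 10 tetrakis(trimethylsilyl) dienol ether of 5; 9 1-methoxyhex-1-yn-3-one
Product: 12 tetrakis(trimethylsilyl) aspidin PB, via bicyclo[2.2.2]octadiene adduct 11 (not isolated)
Conditions: 9 (3 equiv, in portions), toluene, sealed tube, 120 → 160 °C
Reagents that add atoms: none
Why: The electron-rich bis(silyloxy)diene of 10 and the acyl-activated alkyne 9 should combine in a thermal, normal-electron-demand and probably asynchronous [4+2] cycloaddition, and the bicyclo[2.2.2]octa-2,5-diene 11 then undergoes a thermally allowed [4+2] cycloreversion that expels the C5–C6 bridge as ethene, made irreversible by the gain of aromaticity. The closest known reaction is the Alder–Rickert synthesis of resorcinols from 1,3-bis(trimethylsilyloxy)cyclohexa-1,3-dienes and acetylenic ketones or esters, applied here to a 2-alkyl-4-methyl diene and a beta-alkoxy ynone. Ring A is closed as a six-membered carbocycle by suprafacial cycloaddition across the diene termini C1 and C4, not by an ionic cyclisation, the new bonds being C4(CH3)–C(OCH3) and C1(OSiMe3)–C(butanoyl). The two bridgehead stereocentres of 11 are racemic and transient and vanish on aromatisation, so no stereocentre has to be controlled. The selectivity needed is regiochemical: C4, beta to the C3 silyloxy group and vinylogously fed by the C1 silyloxy group, is the more nucleophilic terminus and should bond to the conjugate position of the ynone, which is the methoxy-bearing carbon, so that butanoyl lands next to C1–O and OCH3 next to C–CH3. Chemoselectivity rests on ring B, whose own diene ends on a carbon carrying two acyl groups beside the quaternary CMe2 carbon and should be too electron-poor and hindered to compete.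

Step 6
Reactants: 12 tetrakis(trimethylsilyl) aspidin PB
Product: 13 aspidin PB
Conditions: 0.5 M aq. HCl, THF, 0 °C → rt
Reagents that add atoms: none
Why: Acid-catalysed hydrolysis of aryl and enol trimethylsilyl ethers is fast at 0 °C and avoids the basic media in which methylene-bridged acylphloroglucinols fragment by retro-Michael cleavage, while the aryl methyl ether and the ketones are untouched.

Compound list
1 | flopropione, 1-(2,4,6-trihydroxyphenyl)propan-1-one | CCC(=O)c1c(O)cc(O)cc1O | starting material
2 | propionylfilicinic acid, 3,5-dihydroxy-6,6-dimethyl-2-propanoylcyclohexa-2,4-dien-1-one | CCC(=O)C1=C(O)C=C(O)C(C)(C)C1=O | intermediate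
3 | 4-methylcyclohexane-1,3-dione, racemic | CC1CCC(=O)CC1=O | starting material
4 | ring B Mannich base, 4-[(dimethylamino)methyl]-3,5-dihydroxy-6,6-dimethyl-2-propanoylcyclohexa-2,4-dien-1-one, formed as hydroiodide and freed by NaOAc | CCC(=O)C1=C(O)C(CN(C)C)=C(O)C(C)(C)C1=O | intermediate
5 | 2-[(ring B)methyl]-4-methylcyclohexane-1,3-dione, drawn as mono-enol: 3,5-dihydroxy-4-[(2-hydroxy-5-methyl-6-oxocyclohex-1-en-1-yl)methyl]-6,6-dimethyl-2-propanoylcyclohexa-2,4-dien-1-one, racemic at the stereolabile methyl-bearing carbon | CCC(=O)C1=C(O)C(CC2=C(O)CCC(C)C2=O)=C(O)C(C)(C)C1=O | intermediate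
6 | chloroacetaldehyde dimethyl acetal, 2-chloro-1,1-dimethoxyethane | COC(CCl)OC | starting material
7 | N-methoxy-N-methylbutanamide | CCCC(=O)N(C)OC | starting material
8 | lithium methoxyacetylide | [Li]C#COC | intermediate
9 | 1-methoxyhex-1-yn-3-one | CCCC(=O)C#COC | intermediate
10 | tetrakis(trimethylsilyl) dienol ether of 5: 6,6-dimethyl-4-{[5-methyl-2,6-bis(trimethylsilyloxy)cyclohexa-1,5-dien-1-yl]methyl}-2-propanoyl-3,5-bis(trimethylsilyloxy)cyclohexa-2,4-dien-1-one, no stereocentre | CC1=C(O[Si](C)(C)C)C(CC2=C(O[Si](C)(C)C)C(C)(C)C(=O)C(C(=O)CC)=C2O[Si](C)(C)C)=C(O[Si](C)(C)C)CC1 | intermediate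
11 | bicyclo[2.2.2]octadiene adduct: 2-butanoyl-3-methoxy-4-methyl-1,5-bis(trimethylsilyloxy)bicyclo[2.2.2]octa-2,5-diene carrying the bis(trimethylsilyl) ring B methyl group at C6, racemic, the two bridgeheads being its only stereocentres with relative configuration fixed by the bicycle | CC12CCC(O[Si](C)(C)C)(C(C(=O)CCC)=C1OC)C(CC3=C(O[Si](C)(C)C)C(C)(C)C(=O)C(C(=O)CC)=C3O[Si](C)(C)C)=C2O[Si](C)(C)C | intermediate
12 | tetrakis(trimethylsilyl) aspidin PB, no stereocentre | CCCC(=O)c1c(O[Si](C)(C)C)c(CC2=C(O[Si](C)(C)C)C(C)(C)C(=O)C(C(=O)CC)=C2O[Si](C)(C)C)c(O[Si](C)(C)C)c(C)c1OC | intermediate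
13 | aspidin PB, 4-[(3-butanoyl-2,6-dihydroxy-4-methoxy-5-methylphenyl)methyl]-3,5-dihydroxy-6,6-dimethyl-2-propanoylcyclohexa-2,4-dien-1-one, achiral | CCCC(=O)c1c(O)c(CC2=C(O)C(C)(C)C(=O)C(C(=O)CC)=C2O)c(O)c(C)c1OC | target

Total step count: 6
Longest linear sequence: 5 steps (steps 1, 2, 4, 5, 6); step 3 supplies the ynone convergently.

Steps most likely to fail

Step 5. The cycloaddition may not outrun thermal degradation of the ynone and desilylation of the diene, because a tetrasubstituted diene has to add a donor-substituted alkyne; partial loss of regiocontrol is the secondary concern. The fallback sets out from 2 (through its Mannich base 4) and comes back at 13, bypassing 10 to 12, by making ring A as a free phenol with classical arene chemistry.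
- 2-methylbenzene-1,3,5-triol F1 would be C-acylated with butanoic acid and BF3·OEt2 to 1-(2,4,6-trihydroxy-3-methylphenyl)butan-1-one F2.
- MOMCl and iPr2NEt should cap the para hydroxyl and the less hindered ortho hydroxyl, leaving the chelated hydroxyl beside the methyl group free in 1-[2-hydroxy-4,6-bis(methoxymethoxy)-3-methylphenyl]butan-1-one F3.
- Me2SO4 and K2CO3 in acetone would methylate that hydroxyl to give 1-[2-methoxy-4,6-bis(methoxymethoxy)-3-methylphenyl]butan-1-one F4.
- HCl in MeOH would release 1-(4,6-dihydroxy-2-methoxy-3-methylphenyl)butan-1-one (pseudoaspidinol B) F5, which has a single free ring position between its two hydroxyls.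
- F5 would be joined to 4, generated from 2 as in step 2, by the same Mannich exchange to give 13 directly.

Step 4. Enolisation may go in the wrong direction, toward C6, which would later cost the ring A methyl group as propene. Over-silylation at the propanoyl side chain and acid-induced ring closure of a ring B enol oxygen onto the dione carbonyl are further risks. The fallback sets out from 3 and from 2 (through 4) and comes back at 12, using a homologue in which both directions of enolisation are equivalent.
- 3 would be methylated at C6 through its dianion (LiN(iPr)2, 2.2 equiv, THF; MeI) to 4,6-dimethylcyclohexane-1,3-dione F6, a mixture of diastereomers that does not matter.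
- Mannich exchange with 4 as in step 2 would give 2-[(ring B)methyl]-4,6-dimethylcyclohexane-1,3-dione F7.
- Silylation as in step 4 can give only one conjugated diene, the tetrakis(trimethylsilyl) dienol ether of F7 F8.
- With 9 this should pass through the methyl-substituted bicyclo[2.2.2]octadiene adduct F9, which expels propene instead of ethene and delivers 12.

Step 3. The liberated amines may add in conjugate fashion to the push-pull ynone, or the ynol ether may be hydrated during quench and purification. The fallback sets out from 6 (through 8) and comes back at 9. Acetylide 8 would be added to butanal (CCCC=O) at −78 °C to give racemic 1-methoxyhex-1-yn-3-ol F10, which after a neutral work-up would be oxidised with MnO2 in CH2Cl2 to 9, so that no amine is present once the ynone exists.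

Further compounds
F1 | step 5 | 2-methylbenzene-1,3,5-triol | Cc1c(O)cc(O)cc1O
F2 | step 5 | 1-(2,4,6-trihydroxy-3-methylphenyl)butan-1-one | CCCC(=O)c1c(O)cc(O)c(C)c1O
F3 | step 5 | 1-[2-hydroxy-4,6-bis(methoxymethoxy)-3-methylphenyl]butan-1-one | CCCC(=O)c1c(O)c(C)c(OCOC)cc1OCOC
F4 | step 5 | 1-[2-methoxy-4,6-bis(methoxymethoxy)-3-methylphenyl]butan-1-one | CCCC(=O)c1c(OC)c(C)c(OCOC)cc1OCOC
F5 | step 5 | 1-(4,6-dihydroxy-2-methoxy-3-methylphenyl)butan-1-one (pseudoaspidinol B) | CCCC(=O)c1c(OC)c(C)c(O)cc1O
F6 | step 4 | 4,6-dimethylcyclohexane-1,3-dione | CC1CC(C)C(=O)CC1=O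
F7 | step 4 | 2-[(ring B)methyl]-4,6-dimethylcyclohexane-1,3-dione, drawn as mono-enol | CCC(=O)C1=C(O)C(CC2=C(O)C(C)CC(C)C2=O)=C(O)C(C)(C)C1=O
F8 | step 4 | tetrakis(trimethylsilyl) dienol ether of F7 | CC1=C(O[Si](C)(C)C)C(CC2=C(O[Si](C)(C)C)C(C)(C)C(=O)C(C(=O)CC)=C2O[Si](C)(C)C)=C(O[Si](C)(C)C)C(C)C1
F9 | step 4 | methyl-substituted bicyclo[2.2.2]octadiene adduct of F8 and 9 | CC12CC(C)C(O[Si](C)(C)C)(C(C(=O)CCC)=C1OC)C(CC3=C(O[Si](C)(C)C)C(C)(C)C(=O)C(C(=O)CC)=C3O[Si](C)(C)C)=C2O[Si](C)(C)C
F10 | step 3 | 1-methoxyhex-1-yn-3-ol, racemic | CCCC(O)C#COC
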